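The strategy rests on ring C of the lower unit (O1–C2–C3–C4–C4a–C8a of the flavan-3,4-diol whose C6 carries the other flavan). Its C2 aryl, O3 and O4 alternate from face to face (2,3-trans-3,4-trans), so both C–O bonds are traced back to a C3=C4 alkene that is epoxidised anti to the C2 aryl and hydrolysed with inversion at benzylic C4.
C2, the single stereocentre of that 2-aryl-2H-chromene, is disconnected to a 2-ethoxy-2H-chromene and a 4-(benzyloxy)phenyl boronate (chiral hydroxy acid/Yb(OTf)3 catalysis). The acetal comes from a coumarin and the coumarin from a salicylaldehyde.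
The interflavan bond C4(upper)–C6(lower) is disconnected to an upper 2,3-cis C4 cation (from a 4-methoxy ether) and C5 of 3,4-bis(benzyloxy)-2-hydroxybenzaldehyde. This ring is a weaker nucleophile than the upper ring A, so C6 of the upper unit carries a bromine that shuts off self-condensation and falls in the last hydrogenolysis.
The upper unit comes from the same aldehyde by the same catalytic arylation. Its flav-3-ene is epoxidised, opened with methanol, oxidised at C3 and reduced with a bulky hydride into the 2,3-cis series.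
Ring order: upper ring C (step 3), then lower ring C (step 12). All benzene rings are bought, and the key step closes no lasting ring.

Key step: step 15

Assumption: the sense of induction of the tartaric acid-derived catalyst is taken by analogy. The antipode that gives the (S)-2-aryl-2H-chromene is used in steps 6 and 14, written here as the D-tartaric acid series.
Convention: α is the face of a flavan unit that holds its C2 aryl group and β is the opposite face. U stands for the upper residue (2R,3R,4S)-7,8-bis(benzyloxy)-2-[4-(benzyloxy)phenyl]-6-bromo-3-[(tert-butyldimethylsilyl)oxy]chroman-4-yl (O3 α, bond from C4 β; 2,3-cis-3,4-trans).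
Remark: all 2-aryl-2H-chromenes are handled with exclusion of light and heat, because electrocyclic ring opening would racemise C2.

Step 1
Reactants: 1 2,3,4-trihydroxybenzaldehyde
Product: 2 3,4-bis(benzyloxy)-2-hydroxybenzaldehyde
Conditions: BnBr (2.05 equiv), K2CO3 (2.1 equiv), DMF, 0 °C → rt
Reagents that add atoms: benzyl bromide, BrCc1ccccc1
Why: Williamson etherification in which the C2 hydroxyl, tied up in a hydrogen bond to the formyl oxygen, is the least nucleophilic, so that two equivalents of benzyl bromide should go to O3 and O4.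

Step 2
Reactants: 2 3,4-bis(benzyloxy)-2-hydroxybenzaldehyde
Product: 3 3,4-bis(benzyloxy)-5-bromo-2-hydroxybenzaldehyde
Conditions: NBS (1.0 equiv), MeCN, 0 °C, dark
Reagents that add atoms: N-bromosuccinimide, O=C1CCC(=O)N1Br
Why: Electrophilic aromatic bromination goes para to the free phenol and ortho to the C4 ether, the only doubly activated open position, and places the atom that later blocks C6 of the upper ring A.

Step 3
Reactants: 3 3,4-bis(benzyloxy)-5-bromo-2-hydroxybenzaldehyde
Product: 4 7,8-bis(benzyloxy)-6-bromo-2H-chromen-2-one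
Conditions: Ph3P=C=C=O (1.2 equiv), toluene, 110 °C
Reagents that add atoms: (triphenylphosphoranylidene)ketene, O=C=C=P(c1ccccc1)(c1ccccc1)c1ccccc1
Why: The phenol adds to the cumulated ylide to give an acyl-stabilised phosphorane that closes by intramolecular Wittig olefination on the neighbouring formyl group, which enforces the Z-alkene of the coumarin under neutral conditions.

Step 4
Reactants: 4 7,8-bis(benzyloxy)-6-bromo-2H-chromen-2-one
Product: 6 7,8-bis(benzyloxy)-6-bromo-2-ethoxy-2H-chromene (racemic), via lactol 5 (not isolated)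
Conditions: i-Bu2AlH (1.1 equiv), CH2Cl2, −78 °C; aq Rochelle salt; crude in EtOH, PPTS (10 mol %), 3 Å MS, rt
Reagents that add atoms: ethanol, CCO
Why: Partial lactone reduction stops at the aluminium hemiacetal at low temperature, and acid-catalysed acetalisation of the crude lactol through the benzopyrylium ion traps it as the mixed acetal before the open Z-enal can isomerise.

Step 5
Reactants: 7 4-(benzyloxy)phenylboronic acid
Product: 8 diethyl [4-(benzyloxy)phenyl]boronate
Conditions: EtOH, toluene, reflux over 3 Å MS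
Reagents that add atoms: ethanol, CCO
Why: Esterification of the boronic acid with removal of water gives the exchange-labile diethyl boronate that the chiral hydroxy acid needs for ligand exchange on boron.

Step 6
Reactants: 6 7,8-bis(benzyloxy)-6-bromo-2-ethoxy-2H-chromene; 8 diethyl [4-(benzyloxy)phenyl]boronate
Product: 9 (2S)-7,8-bis(benzyloxy)-2-[4-(benzyloxy)phenyl]-6-bromo-2H-chromene
Conditions: 8 (1.5 equiv), (2S,3S)-4-(dibenzylamino)-2,3-dihydroxy-4-oxobutanoic acid (10 mol %), Yb(OTf)3 (9 mol %), EtOAc, −20 → 4 °C, dark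
Reagents that add atoms: none
Why: In this chiral Brønsted acid/Lewis acid catalysed boronate addition to a chromene acetal the hydroxy acid exchanges onto boron, Yb(OTf)3 helps to ionise the acetal to the planar benzopyrylium ion, and aryl transfer inside the chiral ion pair sets C2 (S in the chromene, the same spatial arrangement as 2R in a flavan).

Step 7
Reactants: 9 (2S)-7,8-bis(benzyloxy)-2-[4-(benzyloxy)phenyl]-6-bromo-2H-chromene
Product: 11 (2R,3S,4R)-7,8-bis(benzyloxy)-2-[4-(benzyloxy)phenyl]-6-bromo-4-methoxychroman-3-ol (2,3-trans-3,4-trans), via epoxide 10 (not isolated)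
Conditions: DMDO (1.2 equiv, acetone), CH2Cl2, −40 → 0 °C, dark; then MeOH, 0 °C → rt
Reagents that add atoms: dimethyldioxirane, CC1(C)OO1; methanol, CO
Why: Dioxirane epoxidation of the electron-rich styrene-type alkene on the β face is followed by anti methanolysis at benzylic C4, and both new centres are provisional because C3 is set again in step 9 and C4 in step 11.

Step 8
Reactants: 11 (2R,3S,4R)-4-methoxyflavan-3-ol
Product: 12 (2R,4R)-7,8-bis(benzyloxy)-2-[4-(benzyloxy)phenyl]-6-bromo-4-methoxychroman-3-one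
Conditions: Dess–Martin periodinane (1.3 equiv), NaHCO3, CH2Cl2, 0 °C → rt
Reagents that add atoms: none
Why: Dess–Martin oxidation under buffered, nearly neutral conditions should give the flavan-3-one without enolisation at the acidic C2–H, and the ketone is used at once.

Step 9
Reactants: 12 (2R,4R)-4-methoxyflavan-3-one
Product: 13 (2R,3R,4R)-7,8-bis(benzyloxy)-2-[4-(benzyloxy)phenyl]-6-bromo-4-methoxychroman-3-ol (2,3-cis-3,4-cis)
Conditions: Li[HB(s-Bu)3] (1.3 equiv), THF, −78 °C; H2O
Reagents that add atoms: none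
Why: In this bulky trialkylborohydride reduction the hydride comes in equatorially from the β face, away from the C2 aryl and the C4 methoxy group, which leaves the C3 hydroxyl axial and cis to the C2 aryl (3R).

Step 10
Reactants: 13 (2R,3R,4R)-4-methoxyflavan-3-ol
Product: 14 (2R,3R,4R)-7,8-bis(benzyloxy)-2-[4-(benzyloxy)phenyl]-6-bromo-3-[(tert-butyldimethylsilyl)oxy]-4-methoxychroman
Conditions: TBSOTf (1.5 equiv), 2,6-lutidine (2.5 equiv), CH2Cl2, −20 → 0 °C
Reagents that add atoms: tert-butyldimethylsilyl triflate, CC(C)(C)[Si](C)(C)OS(=O)(=O)C(F)(F)F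
Why: Silylation with the triflate overcomes the hindrance at the axial hydroxyl while lutidine keeps the C4 ether from ionising, and a silyl ether is taken instead of an ester because the group must outlast i-Bu2AlH in step 13.

Step 11
Reactants: 14 silylated 4-methoxyflavan; 2 3,4-bis(benzyloxy)-2-hydroxybenzaldehyde
Product: 15 3,4-bis(benzyloxy)-2-hydroxy-5-U-benzaldehyde
Conditions: 2 (4 equiv), TMSOTf (0.3 equiv), CH2Cl2, −40 → 0 °C; excess 2 recovered
Reagents that add atoms: none
Why: In this Friedel–Crafts alkylation the C4 cation released from the methyl ether is taken up at C5 of 2 (para to the free hydroxyl, ortho to the C4 ether, meta to the formyl group) from the β face, anti to the axial silyloxy group and the C2 aryl, which sets C4 (S, 3,4-trans), while the C6 bromine keeps the more nucleophilic ring A of 14 from competing.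

Step 12
Reactants: 15 3,4-bis(benzyloxy)-2-hydroxy-5-U-benzaldehyde
Product: 16 7,8-bis(benzyloxy)-6-U-2H-chromen-2-one
Conditions: Ph3P=C=C=O (1.3 equiv), toluene, 100 °C
Reagents that add atoms: (triphenylphosphoranylidene)ketene, O=C=C=P(c1ccccc1)(c1ccccc1)c1ccccc1
Why: Phenol addition to the cumulated ylide and intramolecular Wittig olefination, as in step 3, close the lower ring C under neutral conditions that silyl ether, aryl bromide and benzyl ethers tolerate.

Step 13
Reactants: 16 7,8-bis(benzyloxy)-6-U-2H-chromen-2-one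
Product: 18 7,8-bis(benzyloxy)-2-ethoxy-6-U-2H-chromene (both C2 epimers), via lactol 17 (not isolated)
Conditions: i-Bu2AlH (1.1 equiv), CH2Cl2, −78 °C; aq Rochelle salt; crude in EtOH, PPTS (10 mol %), 3 Å MS, rt
Reagents that add atoms: ethanol, CCO
Why: Partial lactone reduction and acetalisation through the benzopyrylium ion run as in step 4, the lactone being the only reducible group, and the acetal configuration is of no account because C2 becomes planar in the next step.

Step 14
Reactants: 18 7,8-bis(benzyloxy)-2-ethoxy-6-U-2H-chromene; 8 diethyl [4-(benzyloxy)phenyl]boronate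
Product: 19 (2S)-7,8-bis(benzyloxy)-2-[4-(benzyloxy)phenyl]-6-U-2H-chromene
Conditions: 8 (2 equiv), (2S,3S)-4-(dibenzylamino)-2,3-dihydroxy-4-oxobutanoic acid (10 mol %), Yb(OTf)3 (9 mol %), EtOAc, −20 → 4 °C, dark
Reagents that add atoms: none
Why: The same catalytic boronate addition to a chromene acetal sets the lower C2 under catalyst control, since the planar benzopyrylium carbon lies far from the stereocentres of U, and any isomer from imperfect selectivity here or in step 6 is now a diastereomer that chromatography should remove.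

Step 15
Reactants: 19 (2S)-7,8-bis(benzyloxy)-2-[4-(benzyloxy)phenyl]-6-U-2H-chromene
Product: 21 (2R,3S,4R)-7,8-bis(benzyloxy)-2-[4-(benzyloxy)phenyl]-6-U-chroman-3,4-diol (2,3-trans-3,4-trans), via epoxide 20 (not isolated)
Conditions: DMDO (1.2 equiv, acetone), CH2Cl2, −40 → 0 °C, dark; then H2O–acetone (1:4), 0 °C → rt
Reagents that add atoms: dimethyldioxirane, CC1(C)OO1; water, O
Why: Dimethyldioxirane transfers one oxygen atom to the C3=C4 bond of the lower 2H-chromene through a concerted spiro transition state, the known epoxidation of flav-3-enes and other 2H-chromenes, and oxirane 20 is hydrolysed in the same flask by borderline SN2 attack of water at C4. No ring of the target is closed: the only ring formed is the transient oxirane, made by syn addition of the oxygen atom across C3 and C4 and reopened at once by cleavage of its C4–O bond. C3 (S) is set in the oxygen transfer by the C2 aryl group, which covers the α face of the half-chair heterocycle next to C3 and leaves only the β face open, so that O3 ends trans to the aryl group. C4 (R) is set in the hydrolysis by the oxirane itself, because water enters antiperiplanar to the departing oxygen (trans-diaxial opening), so that O4 ends trans to O3. The step needs chemoselectivity for the alkene, which as the only electron-rich styrene-type double bond should consume one equivalent of dioxirane at low temperature far faster than benzyl ethers, arenes or the silyl-protected upper carbinol, and regioselectivity for C4 over C3, which the benzylic position with O1 ortho and O7 para secures. It also needs the opening to stay concerted, which is helped by the absence of acid and by the 7-benzyloxy group, twisted out of conjugation between the 8-benzyloxy group and the bulky residue U at C6, so that a free C4 cation is less accessible than in simpler 7-alkoxyflav-3-enes.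

Step 16
Reactants: 21 silylated, brominated hexabenzyl diol
Product: 22 (2R,3S,4R)-7,8-bis(benzyloxy)-2-[4-(benzyloxy)phenyl]-6-[(2R,3R,4S)-7,8-bis(benzyloxy)-2-[4-(benzyloxy)phenyl]-6-bromo-3-hydroxychroman-4-yl]chroman-3,4-diol
Conditions: Bu4NF (3 equiv), AcOH (3 equiv), THF, rt → 40 °C
Reagents that add atoms: none
Why: Fluoride-induced desilylation reaches the hindered silicon through the small nucleophile, and the acetic acid buffer keeps the medium close to neutral so that the benzylic C4 hydroxyl and the benzyl ethers stay untouched.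

Step 17
Reactants: 22 brominated hexabenzyl triol
Product: 23 (2R,3S,4R)-2-(4-hydroxyphenyl)-6-[(2R,3R,4S)-3,7,8-trihydroxy-2-(4-hydroxyphenyl)chroman-4-yl]chroman-3,4,7,8-tetrol (target)
Conditions: H2 (1 atm), Pd(OH)2/C, NaOAc (1.5 equiv), THF–MeOH, rt, stopped at full debenzylation
Reagents that add atoms: none
Why: In this catalytic hydrogenolysis the six aryl benzyl ethers and the aryl bromide should be cleaved faster than the secondary benzylic C4 alcohol as long as the medium does not turn acidic, which NaOAc secures by taking up the HBr, and no stereocentre is touched.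

Compound list
1 | 2,3,4-trihydroxybenzaldehyde | O=Cc1ccc(O)c(O)c1O | starting material
2 | 3,4-bis(benzyloxy)-2-hydroxybenzaldehyde | O=Cc1ccc(OCc2ccccc2)c(OCc2ccccc2)c1O | intermediate
3 | 3,4-bis(benzyloxy)-5-bromo-2-hydroxybenzaldehyde | O=Cc1cc(Br)c(OCc2ccccc2)c(OCc2ccccc2)c1O | intermediate
4 | 7,8-bis(benzyloxy)-6-bromo-2H-chromen-2-one | O=C1C=Cc2cc(Br)c(OCc3ccccc3)c(OCc3ccccc3)c2O1 | intermediate
5 | 7,8-bis(benzyloxy)-6-bromo-2H-chromen-2-ol (lactol, not isolated) | OC1C=Cc2cc(Br)c(OCc3ccccc3)c(OCc3ccccc3)c2O1 | intermediate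
6 | 7,8-bis(benzyloxy)-6-bromo-2-ethoxy-2H-chromene (racemic) | CCOC1C=Cc2cc(Br)c(OCc3ccccc3)c(OCc3ccccc3)c2O1 | intermediate
7 | 4-(benzyloxy)phenylboronic acid | OB(O)c1ccc(OCc2ccccc2)cc1 | starting material
8 | diethyl [4-(benzyloxy)phenyl]boronate | CCOB(OCC)c1ccc(OCc2ccccc2)cc1 | intermediate
9 | (2S)-7,8-bis(benzyloxy)-2-[4-(benzyloxy)phenyl]-6-bromo-2H-chromene | c5ccccc5COc1ccc([C@H]2Oc3c(cc(Br)c(OCc5ccccc5)c3OCc5ccccc5)C=C2)cc1 | intermediate
10 | 3,4-epoxide of 9, oxygen on the β face (not isolated) | c5ccccc5COc1ccc([C@H]2Oc3c(cc(Br)c(OCc5ccccc5)c3OCc5ccccc5)[C@@H]4O[C@H]24)cc1 | intermediate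
11 | (2R,3S,4R)-7,8-bis(benzyloxy)-2-[4-(benzyloxy)phenyl]-6-bromo-4-methoxychroman-3-ol | c5ccccc5COc1ccc([C@H]2Oc3c(cc(Br)c(OCc5ccccc5)c3OCc5ccccc5)[C@@H](OC)[C@@H]2O)cc1 | intermediate
12 | (2R,4R)-7,8-bis(benzyloxy)-2-[4-(benzyloxy)phenyl]-6-bromo-4-methoxychroman-3-one | c5ccccc5COc1ccc([C@H]2Oc3c(cc(Br)c(OCc5ccccc5)c3OCc5ccccc5)[C@@H](OC)C2=O)cc1 | intermediate
13 | (2R,3R,4R)-7,8-bis(benzyloxy)-2-[4-(benzyloxy)phenyl]-6-bromo-4-methoxychroman-3-ol | c5ccccc5COc1ccc([C@H]2Oc3c(cc(Br)c(OCc5ccccc5)c3OCc5ccccc5)[C@@H](OC)[C@H]2O)cc1 | intermediate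
14 | (2R,3R,4R)-7,8-bis(benzyloxy)-2-[4-(benzyloxy)phenyl]-6-bromo-3-[(tert-butyldimethylsilyl)oxy]-4-methoxychroman | c5ccccc5COc1ccc([C@H]2Oc3c(cc(Br)c(OCc5ccccc5)c3OCc5ccccc5)[C@@H](OC)[C@H]2O[Si](C)(C)C(C)(C)C)cc1 | intermediate
15 | 3,4-bis(benzyloxy)-2-hydroxy-5-U-benzaldehyde | c5ccccc5COc1ccc([C@H]2Oc3c(cc(Br)c(OCc5ccccc5)c3OCc5ccccc5)[C@H](c3cc(C=O)c(O)c(OCc5ccccc5)c3OCc5ccccc5)[C@H]2O[Si](C)(C)C(C)(C)C)cc1 | intermediate
16 | 7,8-bis(benzyloxy)-6-U-2H-chromen-2-one | c5ccccc5COc1ccc([C@H]2Oc3c(cc(Br)c(OCc5ccccc5)c3OCc5ccccc5)[C@H](c3cc4c(c(OCc5ccccc5)c3OCc5ccccc5)OC(=O)C=C4)[C@H]2O[Si](C)(C)C(C)(C)C)cc1 | intermediate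
17 | 7,8-bis(benzyloxy)-6-U-2H-chromen-2-ol (lactol, C2 epimers, not isolated) | c5ccccc5COc1ccc([C@H]2Oc3c(cc(Br)c(OCc5ccccc5)c3OCc5ccccc5)[C@H](c3cc4c(c(OCc5ccccc5)c3OCc5ccccc5)OC(O)C=C4)[C@H]2O[Si](C)(C)C(C)(C)C)cc1 | intermediate
18 | 7,8-bis(benzyloxy)-2-ethoxy-6-U-2H-chromene (C2 epimers) | c5ccccc5COc1ccc([C@H]2Oc3c(cc(Br)c(OCc5ccccc5)c3OCc5ccccc5)[C@H](c3cc4c(c(OCc5ccccc5)c3OCc5ccccc5)OC(OCC)C=C4)[C@H]2O[Si](C)(C)C(C)(C)C)cc1 | intermediate
19 | (2S)-7,8-bis(benzyloxy)-2-[4-(benzyloxy)phenyl]-6-U-2H-chromene (key-step precursor) | c5ccccc5COc1ccc([C@H]2Oc3c(cc(Br)c(OCc5ccccc5)c3OCc5ccccc5)[C@H](c3cc4c(c(OCc5ccccc5)c3OCc5ccccc5)O[C@H](c3ccc(OCc5ccccc5)cc3)C=C4)[C@H]2O[Si](C)(C)C(C)(C)C)cc1 | intermediate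
20 | lower 3,4-epoxide of 19, oxygen on the β face of the lower unit (not isolated) | c5ccccc5COc1ccc([C@H]2Oc3c(cc(Br)c(OCc5ccccc5)c3OCc5ccccc5)[C@H](c3cc4c(c(OCc5ccccc5)c3OCc5ccccc5)O[C@H](c3ccc(OCc5ccccc5)cc3)[C@H]6O[C@H]64)[C@H]2O[Si](C)(C)C(C)(C)C)cc1 | intermediate
21 | (2R,3S,4R)-7,8-bis(benzyloxy)-2-[4-(benzyloxy)phenyl]-6-U-chroman-3,4-diol (key-step product) | c5ccccc5COc1ccc([C@H]2Oc3c(cc(Br)c(OCc5ccccc5)c3OCc5ccccc5)[C@H](c3cc4c(c(OCc5ccccc5)c3OCc5ccccc5)O[C@H](c3ccc(OCc5ccccc5)cc3)[C@@H](O)[C@@H]4O)[C@H]2O[Si](C)(C)C(C)(C)C)cc1 | intermediate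
22 | desilylated 21 (upper C3 hydroxyl free, upper C6 bromine and six benzyl ethers kept) | c5ccccc5COc1ccc([C@H]2Oc3c(cc(Br)c(OCc5ccccc5)c3OCc5ccccc5)[C@H](c3cc4c(c(OCc5ccccc5)c3OCc5ccccc5)O[C@H](c3ccc(OCc5ccccc5)cc3)[C@@H](O)[C@@H]4O)[C@H]2O)cc1 | intermediate
23 | (2R,3S,4R)-2-(4-hydroxyphenyl)-6-[(2R,3R,4S)-3,7,8-trihydroxy-2-(4-hydroxyphenyl)chroman-4-yl]chroman-3,4,7,8-tetrol | Oc1ccc([C@H]2Oc3c(ccc(O)c3O)[C@H](c3cc4c(c(O)c3O)O[C@H](c3ccc(O)cc3)[C@@H](O)[C@@H]4O)[C@H]2O)cc1 | target

Total step count: 17. Longest linear sequence: 16 steps (steps 1–4 and 6–17; step 5 is a side branch, and 2 and 8 are each used twice).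

Steps most likely to fail

Step 11. The formyl-deactivated ring of 2 may attack too slowly, so that the C4 cation is lost through proton loss from C3 or through attack on benzyloxy-substituted rings. The fallback sets out from 2 and 14 and comes back at 15.
- The aldehyde of 2 is masked with propane-1,3-dithiol and BF3·OEt2 as 2-[3,4-bis(benzyloxy)-2-hydroxyphenyl]-1,3-dithiane F1. This removes the acceptor but keeps the position ortho to the phenol blocked.
- F1 is alkylated by 14 under TMSOTf catalysis, para to its hydroxyl, to give the U-substituted dithiane F2.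
- Alkylative hydrolysis (MeI, CaCO3, aqueous MeCN) frees the aldehyde 15.

Step 15. The opening may drift towards a free C4 cation, so that water enters from both faces, or the oxygen transfer may show poor facial selectivity. The fallback sets out from 19 and comes back at 21.
- Syn dihydroxylation with catalytic OsO4 and N-methylmorpholine N-oxide, on the β face of the lower unit, gives the 2,3-trans-3,4-cis diol F3.
- MnO2 oxidises only the benzylic C4 carbinol to the 2,3-trans-dihydroflavonol F4.
- NaBH4 delivers hydride axially to C4. The new hydroxyl is then equatorial and trans to O3, as in the known reduction of 2,3-trans-dihydroflavonols, which gives 21.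

Step 17. The benzylic C4 hydroxyl of the lower unit may be lost by hydrogenolysis while the benzyl ethers are cleaved. The fallback sets out from 22 and comes back at 23.
- MnO2 oxidises the benzylic C4 carbinol of 22 to the hexabenzyl bromo dihydroflavonol F5, in which C4 is an electron-rich aryl ketone that resists hydrogenation.
- H2 over Pd(OH)2/C with NaOAc removes benzyl groups and bromine to give the free phenolic dihydroflavonol F6.
- NaBH4 in EtOH at 0 °C then creates the C4 hydroxyl last, trans to O3, on the unprotected compound and gives 23.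

Further compounds
F1 | step 11 | 2-[3,4-bis(benzyloxy)-2-hydroxyphenyl]-1,3-dithiane | Oc1c(C2SCCCS2)ccc(OCc2ccccc2)c1OCc1ccccc1
F2 | step 11 | 2-[3,4-bis(benzyloxy)-2-hydroxy-5-U-phenyl]-1,3-dithiane | c5ccccc5COc1ccc([C@H]2Oc3c(cc(Br)c(OCc5ccccc5)c3OCc5ccccc5)[C@H](c3cc(C6SCCCS6)c(O)c(OCc5ccccc5)c3OCc5ccccc5)[C@H]2O[Si](C)(C)C(C)(C)C)cc1
F3 | step 15 | (2R,3S,4S)-7,8-bis(benzyloxy)-2-[4-(benzyloxy)phenyl]-6-U-chroman-3,4-diol (2,3-trans-3,4-cis) | c5ccccc5COc1ccc([C@H]2Oc3c(cc(Br)c(OCc5ccccc5)c3OCc5ccccc5)[C@H](c3cc4c(c(OCc5ccccc5)c3OCc5ccccc5)O[C@H](c3ccc(OCc5ccccc5)cc3)[C@@H](O)[C@H]4O)[C@H]2O[Si](C)(C)C(C)(C)C)cc1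
F4 | step 15 | (2R,3R)-7,8-bis(benzyloxy)-2-[4-(benzyloxy)phenyl]-3-hydroxy-6-U-chroman-4-one | c5ccccc5COc1ccc([C@H]2Oc3c(cc(Br)c(OCc5ccccc5)c3OCc5ccccc5)[C@H](c3cc4c(c(OCc5ccccc5)c3OCc5ccccc5)O[C@H](c3ccc(OCc5ccccc5)cc3)[C@@H](O)C4=O)[C@H]2O[Si](C)(C)C(C)(C)C)cc1
F5 | step 17 | (2R,3R)-7,8-bis(benzyloxy)-2-[4-(benzyloxy)phenyl]-6-[(2R,3R,4S)-7,8-bis(benzyloxy)-2-[4-(benzyloxy)phenyl]-6-bromo-3-hydroxychroman-4-yl]-3-hydroxychroman-4-one | c5ccccc5COc1ccc([C@H]2Oc3c(cc(Br)c(OCc5ccccc5)c3OCc5ccccc5)[C@H](c3cc4c(c(OCc5ccccc5)c3OCc5ccccc5)O[C@H](c3ccc(OCc5ccccc5)cc3)[C@@H](O)C4=O)[C@H]2O)cc1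
F6 | step 17 | (2R,3R)-3,7,8-trihydroxy-2-(4-hydroxyphenyl)-6-[(2R,3R,4S)-3,7,8-trihydroxy-2-(4-hydroxyphenyl)chroman-4-yl]chroman-4-one | Oc1ccc([C@H]2Oc3c(ccc(O)c3O)[C@H](c3cc4c(c(O)c3O)O[C@H](c3ccc(O)cc3)[C@@H](O)C4=O)[C@H]2O)cc1
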